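The oxocane is carried through the route masked as a bicyclic ketal. C6 is a ketal carbon bonded to O10 and O12, giving a 2,9-dioxabicyclo[3.3.1]nonane of two six-membered rings whose eight-membered perimeter (C6–C12 plus O12) is the target ring. The key step exploits this 1,3-relationship of O10 and O12 and the C9 hydroxyl next to O10. i-Bu2AlH, anchored on O9, cuts the C6–O10 bridge and delivers hydride to C6. In one operation this uncovers the cis-2,8-disubstituted oxocane, sets C6 and frees the C9,C10-diol. The precursor is the ketal with C7 and C13 silyl ethers, a C4 benzyl ether and a free C9 hydroxyl.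

Key step: step 18

Remark: locants C1–C15 follow the carbon chain of the target (C1 = alkyne CH, ring oxygen on C6 and C12). O9 is kept as a 4-methoxybenzyl ether until the ketal is closed, because a free C9 hydroxyl would divert the C6 ketone into the 2,7-dioxabicyclo[2.2.1]heptane with O10.

Step 1
Reactants: 1 methyl (2S)-2-hydroxybutanoate
Product: 2 methyl (2S)-2-[(tert-butyldimethylsilyl)oxy]butanoate
Conditions: TBSCl, imidazole, DMF, 0 °C → rt
Reagents that add atoms: tert-butyldimethylsilyl chloride, CC(C)(C)[Si](C)(C)Cl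
Why: Imidazole-assisted O-silylation of the secondary alcohol touches only oxygen, so the C13 stereocentre from the chiral pool is carried over unchanged.

Step 2
Reactants: 2 methyl (2S)-2-[(tert-butyldimethylsilyl)oxy]butanoate
Product: 3 (2S)-2-[(tert-butyldimethylsilyl)oxy]butanal
Conditions: i-Bu2AlH, CH2Cl2, −78 °C; aq. potassium sodium tartrate
Reagents that add atoms: none
Why: Partial ester reduction by i-Bu2AlH stops at the tetrahedral aluminium hemiacetal at −78 °C and should give the α-silyloxy aldehyde, which is used crude to avoid epimerisation.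

Step 3
Reactants: 3 (2S)-2-[(tert-butyldimethylsilyl)oxy]butanal; 4 2-(trimethylsilyloxy)buta-1,3-diene
Product: 5 (5R,6S)-6-[(tert-butyldimethylsilyl)oxy]-5-hydroxyoct-1-en-3-one
Conditions: BF3·OEt2, CH2Cl2, −78 °C; aq. NaHCO3
Reagents that add atoms: none
Why: Mukaiyama aldol addition in which the monodentate Lewis acid lets the α-silyloxy aldehyde react through the polar Felkin–Anh arrangement, so the enol silane should add anti to the C13 oxygen and set C12 (R); the minor epimer should be separable at the diol stage.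

Step 4
Reactants: 5 (5R,6S)-6-[(tert-butyldimethylsilyl)oxy]-5-hydroxyoct-1-en-3-one
Product: 7 (3S,5R,6S)-6-[(tert-butyldimethylsilyl)oxy]oct-1-ene-3,5-diol, via O-diethylboryl chelate 6 (not isolated)
Conditions: Et2BOMe, THF/MeOH (4:1), −78 °C; NaBH4; MeOH co-evaporation
Reagents that add atoms: none
Why: Narasaka–Prasad reduction, in which borohydride attacks the six-membered boron chelate of the β-hydroxy ketone from the axial direction, should give the 1,3-syn diol by 1,2-reduction and set C10 (S).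

Step 5
Reactants: 7 (3S,5R,6S)-6-[(tert-butyldimethylsilyl)oxy]oct-1-ene-3,5-diol
Product: 8 tert-butyl{(1S)-1-[(4R,6S)-6-ethenyl-2,2-dimethyl-1,3-dioxan-4-yl]propoxy}dimethylsilane
Conditions: 2,2-dimethoxypropane, PPTS, CH2Cl2, rt
Reagents that add atoms: 2,2-dimethoxypropane, COC(C)(C)OC
Why: Acid-catalysed transketalisation closes the syn-1,3-diol to the chair 1,3-dioxane with both substituents equatorial.

Step 6
Reactants: 8 tert-butyl{(1S)-1-[(4R,6S)-6-ethenyl-2,2-dimethyl-1,3-dioxan-4-yl]propoxy}dimethylsilane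
Product: 10 (4S,6R)-6-{(1S)-1-[(tert-butyldimethylsilyl)oxy]propyl}-2,2-dimethyl-1,3-dioxane-4-carbaldehyde, via secondary ozonide 9 (not isolated)
Conditions: O3, CH2Cl2, −78 °C; PPh3, −78 °C → rt
Reagents that add atoms: ozone, [O-][O+]=O
Why: Ozonolysis of the terminal alkene (Criegee mechanism) with reductive work-up should give the C9 aldehyde, while silyl ether and acetonide are inert.

Step 7
Reactants: 10 (4S,6R)-6-{(1S)-1-[(tert-butyldimethylsilyl)oxy]propyl}-2,2-dimethyl-1,3-dioxane-4-carbaldehyde; 11 allylmagnesium bromide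
Product: 13 (1R)-1-[(4S,6R)-6-{(1S)-1-[(tert-butyldimethylsilyl)oxy]propyl}-2,2-dimethyl-1,3-dioxan-4-yl]but-3-en-1-ol, via B-allyldiisopinocampheylborane 12 (not isolated)
Conditions: (+)-Ipc2BOMe, Et2O, 0 °C → rt; then 10, −78 °C; NaOH, H2O2
Reagents that add atoms: none
Why: Brown allylboration through a chair Zimmerman–Traxler transition state, in which the isopinocampheyl groups of the (−)-α-pinene series should direct allyl to the Re face of the aldehyde and set C9 (R) under reagent control.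

Step 8
Reactants: 13 (1R)-1-[(4S,6R)-6-{(1S)-1-[(tert-butyldimethylsilyl)oxy]propyl}-2,2-dimethyl-1,3-dioxan-4-yl]but-3-en-1-ol
Product: 14 tert-butyl{(1S)-1-[(4R,6S)-6-{(1R)-1-[(4-methoxybenzyl)oxy]but-3-en-1-yl}-2,2-dimethyl-1,3-dioxan-4-yl]propoxy}dimethylsilane
Conditions: NaH, PMBCl, n-Bu4NI (cat.), THF/DMF, 0 °C → rt
Reagents that add atoms: 4-methoxybenzyl chloride, COc1ccc(CCl)cc1
Why: Williamson etherification of the sodium alkoxide masks O9 with a group that survives acid and base and can later be removed oxidatively beside the benzyl ether.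

Step 9
Reactants: 14 tert-butyl{(1S)-1-[(4R,6S)-6-{(1R)-1-[(4-methoxybenzyl)oxy]but-3-en-1-yl}-2,2-dimethyl-1,3-dioxan-4-yl]propoxy}dimethylsilane
Product: 16 (3R)-3-[(4S,6R)-6-{(1S)-1-[(tert-butyldimethylsilyl)oxy]propyl}-2,2-dimethyl-1,3-dioxan-4-yl]-3-[(4-methoxybenzyl)oxy]propanal, via vicinal diol 15 (not isolated)
Conditions: OsO4 (cat.), NaIO4, 2,6-lutidine, dioxane/H2O (3:1), rt
Reagents that add atoms: osmium tetroxide, O=[Os](=O)(=O)=O (catalytic oxygen carrier); sodium periodate, [Na+].[O-]I(=O)(=O)=O (terminal oxygen source)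
Why: Lemieux–Johnson oxidation (osmylation, then periodate glycol cleavage) should shorten the allyl group to the C7 aldehyde without touching the electron-rich arene that ozone could attack.

Step 10
Reactants: 17 3-(benzyloxy)propanal; 18 propane-1,3-dithiol
Product: 19 2-[2-(benzyloxy)ethyl]-1,3-dithiane
Conditions: BF3·OEt2 (cat.), CH2Cl2, 0 °C → rt
Reagents that add atoms: none
Why: Lewis acid-catalysed dithioacetalisation of the aldehyde gives the Corey–Seebach acyl-anion precursor that will become C4–C6.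

Step 11
Reactants: 16 (3R)-3-[(4S,6R)-6-{(1S)-1-[(tert-butyldimethylsilyl)oxy]propyl}-2,2-dimethyl-1,3-dioxan-4-yl]-3-[(4-methoxybenzyl)oxy]propanal; 19 2-[2-(benzyloxy)ethyl]-1,3-dithiane
Product: 21 (3R)-1-{2-[2-(benzyloxy)ethyl]-1,3-dithian-2-yl}-3-[(4S,6R)-6-{(1S)-1-[(tert-butyldimethylsilyl)oxy]propyl}-2,2-dimethyl-1,3-dioxan-4-yl]-3-[(4-methoxybenzyl)oxy]propan-1-ol (both C1 epimers), via 2-lithio-1,3-dithiane 20 (not isolated)
Conditions: t-BuLi, THF/HMPA (9:1), −78 °C; then 16, −78 °C; H2O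
Reagents that add atoms: none
Why: Corey–Seebach umpolung, in which the lithiated dithiane adds to the aldehyde, forms the C6–C7 bond; the C7 epimers are not separated because the next step removes this centre.

Step 12
Reactants: 21 (3R)-1-{2-[2-(benzyloxy)ethyl]-1,3-dithian-2-yl}-3-[(4S,6R)-6-{(1S)-1-[(tert-butyldimethylsilyl)oxy]propyl}-2,2-dimethyl-1,3-dioxan-4-yl]-3-[(4-methoxybenzyl)oxy]propan-1-ol
Product: 22 (3R)-1-{2-[2-(benzyloxy)ethyl]-1,3-dithian-2-yl}-3-[(4S,6R)-6-{(1S)-1-[(tert-butyldimethylsilyl)oxy]propyl}-2,2-dimethyl-1,3-dioxan-4-yl]-3-[(4-methoxybenzyl)oxy]propan-1-one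
Conditions: SO3·pyridine, DMSO, i-Pr2NEt, CH2Cl2, 0 °C; aq. NaHCO3
Reagents that add atoms: none
Why: Parikh–Doering oxidation with activated DMSO should convert the carbinol into the 2-acyl-1,3-dithiane without oxidising sulfur.

Step 13
Reactants: 22 (3R)-1-{2-[2-(benzyloxy)ethyl]-1,3-dithian-2-yl}-3-[(4S,6R)-6-{(1S)-1-[(tert-butyldimethylsilyl)oxy]propyl}-2,2-dimethyl-1,3-dioxan-4-yl]-3-[(4-methoxybenzyl)oxy]propan-1-one
Product: 23 (1R,3R)-1-{2-[2-(benzyloxy)ethyl]-1,3-dithian-2-yl}-3-[(4S,6R)-6-{(1S)-1-[(tert-butyldimethylsilyl)oxy]propyl}-2,2-dimethyl-1,3-dioxan-4-yl]-3-[(4-methoxybenzyl)oxy]propan-1-ol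
Conditions: (S)-2-methyl-CBS-oxazaborolidine, BH3·SMe2, THF, −20 °C; MeOH
Reagents that add atoms: none
Why: Corey–Bakshi–Shibata reduction, in which the quaternary dithianyl carbon is the large and CH2 the small ketone substituent, so the (S)-oxazaborolidine should deliver hydride to the face that gives the C7 (R) alcohol.

Step 14
Reactants: 23 (1R,3R)-1-{2-[2-(benzyloxy)ethyl]-1,3-dithian-2-yl}-3-[(4S,6R)-6-{(1S)-1-[(tert-butyldimethylsilyl)oxy]propyl}-2,2-dimethyl-1,3-dioxan-4-yl]-3-[(4-methoxybenzyl)oxy]propan-1-ol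
Product: 24 tert-butyldimethylsilyl ether of 23 at the C7 oxygen
Conditions: TBSOTf, 2,6-lutidine, CH2Cl2, −78 → 0 °C
Reagents that add atoms: tert-butyldimethylsilyl trifluoromethanesulfonate, CC(C)(C)[Si](C)(C)OS(=O)(=O)C(F)(F)F
Why: Silyl triflate silylation of the hindered secondary alcohol installs the non-coordinating C7 silyl ether that the key step requires.

Step 15
Reactants: 24 tert-butyldimethylsilyl ether of 23 at the C7 oxygen
Product: 25 (4R,6R)-1-(benzyloxy)-4-[(tert-butyldimethylsilyl)oxy]-6-[(4S,6R)-6-{(1S)-1-[(tert-butyldimethylsilyl)oxy]propyl}-2,2-dimethyl-1,3-dioxan-4-yl]-6-[(4-methoxybenzyl)oxy]hexan-3-one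
Conditions: MeI, CaCO3, MeCN/H2O (9:1), 45 °C
Reagents that add atoms: water, O
Why: Alkylative dithiane hydrolysis (S-methylation, then hydrolysis of the sulfonium ion, buffered by CaCO3) should unmask the C6 ketone under near-neutral conditions that spare the acetonide and the benzylic and silyl ethers.

Step 16
Reactants: 25 (4R,6R)-1-(benzyloxy)-4-[(tert-butyldimethylsilyl)oxy]-6-[(4S,6R)-6-{(1S)-1-[(tert-butyldimethylsilyl)oxy]propyl}-2,2-dimethyl-1,3-dioxan-4-yl]-6-[(4-methoxybenzyl)oxy]hexan-3-one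
Product: 27 (1R,3R,5S,6R,8R)-1-[2-(benzyloxy)ethyl]-8-[(tert-butyldimethylsilyl)oxy]-3-{(1S)-1-[(tert-butyldimethylsilyl)oxy]propyl}-6-[(4-methoxybenzyl)oxy]-2,9-dioxabicyclo[3.3.1]nonane, via dihydroxy ketone 26 (not isolated)
Conditions: PPTS, MeOH/CH2Cl2, rt; then PPTS, PhH, 4 Å MS, 50 °C
Reagents that add atoms: none
Why: Acid-catalysed acetonide methanolysis and intramolecular ketalisation under thermodynamic control, in which O10 closes the tetrahydropyran and O12 the second six-membered ring while blocked O9 cannot compete; C6 is fixed by the bicycle, and the syn-10,12 relationship forces the C12 side chain endo, so the dioxane ring should sit as a boat.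

Step 17
Reactants: 27 (1R,3R,5S,6R,8R)-1-[2-(benzyloxy)ethyl]-8-[(tert-butyldimethylsilyl)oxy]-3-{(1S)-1-[(tert-butyldimethylsilyl)oxy]propyl}-6-[(4-methoxybenzyl)oxy]-2,9-dioxabicyclo[3.3.1]nonane
Product: 28 (1R,3R,5S,6R,8R)-1-[2-(benzyloxy)ethyl]-8-[(tert-butyldimethylsilyl)oxy]-3-{(1S)-1-[(tert-butyldimethylsilyl)oxy]propyl}-2,9-dioxabicyclo[3.3.1]nonan-6-ol
Conditions: DDQ, CH2Cl2/pH 7 buffer (10:1), 0 °C
Reagents that add atoms: none
Why: Oxidative cleavage of the 4-methoxybenzyl ether by DDQ (benzylic hydride abstraction, then hydrolysis) should free the C9 hydroxyl while the benzyl ether, the silyl ethers and the ketal stay.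

Step 18
Reactants: 28 (1R,3R,5S,6R,8R)-1-[2-(benzyloxy)ethyl]-8-[(tert-butyldimethylsilyl)oxy]-3-{(1S)-1-[(tert-butyldimethylsilyl)oxy]propyl}-2,9-dioxabicyclo[3.3.1]nonan-6-ol
Product: 30 (2R,3R,5R,6S,8R)-2-[2-(benzyloxy)ethyl]-3-[(tert-butyldimethylsilyl)oxy]-8-{(1S)-1-[(tert-butyldimethylsilyl)oxy]propyl}oxocane-5,6-diol, via C9 aluminium alkoxide 29 (not isolated)
Conditions: i-Bu2AlH (6 equiv), CH2Cl2, −78 → 0 °C; aq. potassium sodium tartrate
Reagents that add atoms: none
Why: The free C9 hydroxyl reacts first to give the aluminium alkoxide 29, whose metal bridges O9 and the gauche bridging O10 in a five-membered chelate and so weakens only the C6–O10 bond; this bond ionises with help from an O12 lone pair to the eight-membered oxocarbenium ion, and a hydride held in the alkoxide-bridged aluminium aggregate is transferred to C6 on the face that O10 has just left. The closest known reaction type is the i-Bu2AlH reductive cleavage of bicyclic ketals to cis-α,α′-disubstituted oxepanes and oxocanes, combined with alkoxide-directed aluminium hydride opening of acetals. The oxocane is not closed by a new bond: it is the perimeter of the bicycle and is released when the one-atom O10 bridge is cut, so no cyclisation mode has to be satisfied. The new stereocentre C6 is controlled by the bicycle itself, because hydride enters where the bridge was (retention), which should place H syn to O10 and the C5 arm on the face of the C12 side chain (cis-2,8, 6R). The step needs regioselectivity for C6–O10 over C6–O12 cleavage (the latter would give a tetrahydropyran); this should be secured by the C9 alkoxide chelate, by the bulky non-coordinating silyl ethers at C7 and C13 that flank O12, and by the non-coordinating solvent.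

Step 19
Reactants: 30 (2R,3R,5R,6S,8R)-2-[2-(benzyloxy)ethyl]-3-[(tert-butyldimethylsilyl)oxy]-8-{(1S)-1-[(tert-butyldimethylsilyl)oxy]propyl}oxocane-5,6-diol
Product: 31 9,10-O-isopropylidene acetal of 30 (cis-fused 2,2-dimethyl-1,3-dioxolane)
Conditions: 2,2-dimethoxypropane, PPTS, CH2Cl2, rt
Reagents that add atoms: 2,2-dimethoxypropane, COC(C)(C)OC
Why: Acetonide formation on the cis-9,10-diol gives a five-membered dioxolane and sets this diol apart from the two silyl-protected oxygens.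

Step 20
Reactants: 31 9,10-O-isopropylidene acetal of 30
Product: 32 C4 primary alcohol (debenzylated 31)
Conditions: H2 (1 atm), Pd/C, EtOAc, rt
Reagents that add atoms: none
Why: Hydrogenolysis of the benzyl ether over Pd/C should be clean because no alkene or sulfur is present at this stage.

Step 21
Reactants: 32 C4 primary alcohol (debenzylated 31)
Product: 33 C4 aldehyde: 2-(oxocan-2-yl)acetaldehyde carrying the 7,13-bis-silyl ethers and the 9,10-acetonide
Conditions: Dess–Martin periodinane, NaHCO3, CH2Cl2, 0 °C → rt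
Reagents that add atoms: none
Why: Dess–Martin oxidation converts the primary alcohol to the aldehyde under buffered, non-basic conditions that should avoid β-elimination of the ring oxygen.

Step 22
Reactants: 33 C4 aldehyde; 34 1,3-bis(triisopropylsilyl)propyne
Product: 37 (3Z)-enyne with a triisopropylsilyl group on C1 and the 7,13-bis-silyl ethers and 9,10-acetonide in place, via lithiated bis(silyl)propyne 35 (not isolated), via β-silyl alkoxide adduct 36 (not isolated)
Conditions: n-BuLi, THF, −20 °C (34); then 33, −78 °C → rt; H2O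
Reagents that add atoms: none
Why: Peterson olefination, in which the lithiated propargyl silane adds to the aldehyde and the β-silyl alkoxide undergoes syn elimination, should give the (Z)-enyne because the bulky silyl groups bias the addition.

Step 23
Reactants: 37 (3Z)-enyne with a triisopropylsilyl group on C1
Product: 38 (3Z,6R,7R,9R,10S,12R,13S)-6,12-epoxy-9,10-(isopropylidenedioxy)pentadec-3-en-1-yne-7,13-diol
Conditions: n-Bu4NF, THF, 0 °C → rt
Reagents that add atoms: none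
Why: Fluoride-mediated desilylation should remove the alkynyl silane and both silyl ethers in one operation while the acetonide stays.

Step 24
Reactants: 38 (3Z,6R,7R,9R,10S,12R,13S)-6,12-epoxy-9,10-(isopropylidenedioxy)pentadec-3-en-1-yne-7,13-diol
Product: 39 7,13-di-O-acetate of 38
Conditions: Ac2O, pyridine, DMAP (cat.), CH2Cl2, rt
Reagents that add atoms: acetic anhydride, CC(=O)OC(C)=O
Why: DMAP-catalysed acylation esterifies the two free secondary alcohols.

Step 25
Reactants: 39 7,13-di-O-acetate of 38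
Product: 40 (3Z,6R,7R,9R,10S,12R,13S)-7,13-diacetoxy-6,12-epoxypentadec-3-en-1-yne-9,10-diol (target)
Conditions: AcOH/H2O (4:1), 40 °C
Reagents that add atoms: none
Why: Mild aqueous acid hydrolysis of the dioxolane should leave the acetates and the enyne intact, and acyl migration is not expected under acidic conditions.

Compound list
1 | methyl (2S)-2-hydroxybutanoate | CC[C@H](O)C(=O)OC | starting material
2 | methyl (2S)-2-[(tert-butyldimethylsilyl)oxy]butanoate | CC[C@H](O[Si](C)(C)C(C)(C)C)C(=O)OC | intermediate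
3 | (2S)-2-[(tert-butyldimethylsilyl)oxy]butanal | CC[C@H](O[Si](C)(C)C(C)(C)C)C=O | intermediate
4 | 2-(trimethylsilyloxy)buta-1,3-diene | C=CC(=C)O[Si](C)(C)C | starting material
5 | (5R,6S)-6-[(tert-butyldimethylsilyl)oxy]-5-hydroxyoct-1-en-3-one | CC[C@H](O[Si](C)(C)C(C)(C)C)[C@H](O)CC(=O)C=C | intermediate
6 | O-diethylboryl chelate of 5, (5R,6S)-6-[(tert-butyldimethylsilyl)oxy]-5-[(diethylboranyl)oxy]oct-1-en-3-one | CC[C@H](O[Si](C)(C)C(C)(C)C)[C@H](OB(CC)CC)CC(=O)C=C | intermediate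
7 | (3S,5R,6S)-6-[(tert-butyldimethylsilyl)oxy]oct-1-ene-3,5-diol | CC[C@H](O[Si](C)(C)C(C)(C)C)[C@H](O)C[C@H](O)C=C | intermediate
8 | tert-butyl{(1S)-1-[(4R,6S)-6-ethenyl-2,2-dimethyl-1,3-dioxan-4-yl]propoxy}dimethylsilane | CC[C@H](O[Si](C)(C)C(C)(C)C)[C@H]1C[C@@H](C=C)OC(C)(C)O1 | intermediate
9 | secondary ozonide of 8, 3-[(4S,6R)-6-{(1S)-1-[(tert-butyldimethylsilyl)oxy]propyl}-2,2-dimethyl-1,3-dioxan-4-yl]-1,2,4-trioxolane (epimers at the trioxolane carbon) | CC[C@H](O[Si](C)(C)C(C)(C)C)[C@H]1C[C@@H](C2OCOO2)OC(C)(C)O1 | intermediate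
10 | (4S,6R)-6-{(1S)-1-[(tert-butyldimethylsilyl)oxy]propyl}-2,2-dimethyl-1,3-dioxane-4-carbaldehyde | CC[C@H](O[Si](C)(C)C(C)(C)C)[C@H]1C[C@@H](C=O)OC(C)(C)O1 | intermediate
11 | allylmagnesium bromide | C=CC[Mg]Br | starting material
12 | B-allyldiisopinocampheylborane of the (−)-α-pinene series | C=CCB([C@H]1C[C@H]2C[C@@H]([C@@H]1C)C2(C)C)[C@H]1C[C@H]2C[C@@H]([C@@H]1C)C2(C)C | intermediate
13 | (1R)-1-[(4S,6R)-6-{(1S)-1-[(tert-butyldimethylsilyl)oxy]propyl}-2,2-dimethyl-1,3-dioxan-4-yl]but-3-en-1-ol | CC[C@H](O[Si](C)(C)C(C)(C)C)[C@H]1C[C@@H]([C@H](O)CC=C)OC(C)(C)O1 | intermediate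
14 | tert-butyl{(1S)-1-[(4R,6S)-6-{(1R)-1-[(4-methoxybenzyl)oxy]but-3-en-1-yl}-2,2-dimethyl-1,3-dioxan-4-yl]propoxy}dimethylsilane | CC[C@H](O[Si](C)(C)C(C)(C)C)[C@H]1C[C@@H]([C@H](OCc2ccc(OC)cc2)CC=C)OC(C)(C)O1 | intermediate
15 | (4R)-4-[(4S,6R)-6-{(1S)-1-[(tert-butyldimethylsilyl)oxy]propyl}-2,2-dimethyl-1,3-dioxan-4-yl]-4-[(4-methoxybenzyl)oxy]butane-1,2-diol (C2 epimers) | CC[C@H](O[Si](C)(C)C(C)(C)C)[C@H]1C[C@@H]([C@H](OCc2ccc(OC)cc2)CC(O)CO)OC(C)(C)O1 | intermediate
16 | (3R)-3-[(4S,6R)-6-{(1S)-1-[(tert-butyldimethylsilyl)oxy]propyl}-2,2-dimethyl-1,3-dioxan-4-yl]-3-[(4-methoxybenzyl)oxy]propanal | CC[C@H](O[Si](C)(C)C(C)(C)C)[C@H]1C[C@@H]([C@H](OCc2ccc(OC)cc2)CC=O)OC(C)(C)O1 | intermediate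
17 | 3-(benzyloxy)propanal | O=CCCOCc1ccccc1 | starting material
18 | propane-1,3-dithiol | SCCCS | starting material
19 | 2-[2-(benzyloxy)ethyl]-1,3-dithiane | C1CSC(CCOCc2ccccc2)SC1 | intermediate
20 | 2-[2-(benzyloxy)ethyl]-2-lithio-1,3-dithiane | [Li]C1(CCOCc2ccccc2)SCCCS1 | intermediate
21 | (3R)-1-{2-[2-(benzyloxy)ethyl]-1,3-dithian-2-yl}-3-[(4S,6R)-6-{(1S)-1-[(tert-butyldimethylsilyl)oxy]propyl}-2,2-dimethyl-1,3-dioxan-4-yl]-3-[(4-methoxybenzyl)oxy]propan-1-ol (C1 epimers) | CC[C@H](O[Si](C)(C)C(C)(C)C)[C@H]1C[C@@H]([C@H](OCc2ccc(OC)cc2)CC(O)C2(CCOCc3ccccc3)SCCCS2)OC(C)(C)O1 | intermediate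
22 | (3R)-1-{2-[2-(benzyloxy)ethyl]-1,3-dithian-2-yl}-3-[(4S,6R)-6-{(1S)-1-[(tert-butyldimethylsilyl)oxy]propyl}-2,2-dimethyl-1,3-dioxan-4-yl]-3-[(4-methoxybenzyl)oxy]propan-1-one | CC[C@H](O[Si](C)(C)C(C)(C)C)[C@H]1C[C@@H]([C@H](OCc2ccc(OC)cc2)CC(=O)C2(CCOCc3ccccc3)SCCCS2)OC(C)(C)O1 | intermediate
23 | (1R,3R)-1-{2-[2-(benzyloxy)ethyl]-1,3-dithian-2-yl}-3-[(4S,6R)-6-{(1S)-1-[(tert-butyldimethylsilyl)oxy]propyl}-2,2-dimethyl-1,3-dioxan-4-yl]-3-[(4-methoxybenzyl)oxy]propan-1-ol | CC[C@H](O[Si](C)(C)C(C)(C)C)[C@H]1C[C@@H]([C@H](OCc2ccc(OC)cc2)C[C@@H](O)C2(CCOCc3ccccc3)SCCCS2)OC(C)(C)O1 | intermediate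
24 | tert-butyldimethylsilyl ether of 23 at the C7 oxygen (7R,9R,10S,12R,13S) | CC[C@H](O[Si](C)(C)C(C)(C)C)[C@H]1C[C@@H]([C@H](OCc2ccc(OC)cc2)C[C@@H](O[Si](C)(C)C(C)(C)C)C2(CCOCc3ccccc3)SCCCS2)OC(C)(C)O1 | intermediate
25 | (4R,6R)-1-(benzyloxy)-4-[(tert-butyldimethylsilyl)oxy]-6-[(4S,6R)-6-{(1S)-1-[(tert-butyldimethylsilyl)oxy]propyl}-2,2-dimethyl-1,3-dioxan-4-yl]-6-[(4-methoxybenzyl)oxy]hexan-3-one | CC[C@H](O[Si](C)(C)C(C)(C)C)[C@H]1C[C@@H]([C@H](OCc2ccc(OC)cc2)C[C@@H](O[Si](C)(C)C(C)(C)C)C(=O)CCOCc2ccccc2)OC(C)(C)O1 | intermediate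
26 | (4R,6R,7S,9R,10S)-1-(benzyloxy)-4,10-bis[(tert-butyldimethylsilyl)oxy]-7,9-dihydroxy-6-[(4-methoxybenzyl)oxy]dodecan-3-one | CC[C@H](O[Si](C)(C)C(C)(C)C)[C@H](O)C[C@H](O)[C@H](OCc1ccc(OC)cc1)C[C@@H](O[Si](C)(C)C(C)(C)C)C(=O)CCOCc1ccccc1 | intermediate
27 | (1R,3R,5S,6R,8R)-1-[2-(benzyloxy)ethyl]-8-[(tert-butyldimethylsilyl)oxy]-3-{(1S)-1-[(tert-butyldimethylsilyl)oxy]propyl}-6-[(4-methoxybenzyl)oxy]-2,9-dioxabicyclo[3.3.1]nonane | c1ccccc1COCC[C@]12O[C@@H]([C@H](CC)O[Si](C)(C)C(C)(C)C)C[C@H](O1)[C@H](OCc3ccc(OC)cc3)C[C@H]2O[Si](C)(C)C(C)(C)C | intermediate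
28 | (1R,3R,5S,6R,8R)-1-[2-(benzyloxy)ethyl]-8-[(tert-butyldimethylsilyl)oxy]-3-{(1S)-1-[(tert-butyldimethylsilyl)oxy]propyl}-2,9-dioxabicyclo[3.3.1]nonan-6-ol (C6 ketal carbon, O10 bridge, free C9 hydroxyl) | c1ccccc1COCC[C@]12O[C@@H]([C@H](CC)O[Si](C)(C)C(C)(C)C)C[C@H](O1)[C@H](O)C[C@H]2O[Si](C)(C)C(C)(C)C | intermediate
29 | diisobutylaluminium alkoxide of 28 at O9 | c1ccccc1COCC[C@]12O[C@@H]([C@H](CC)O[Si](C)(C)C(C)(C)C)C[C@H](O1)[C@H](O[Al](CC(C)C)CC(C)C)C[C@H]2O[Si](C)(C)C(C)(C)C | intermediate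
30 | (2R,3R,5R,6S,8R)-2-[2-(benzyloxy)ethyl]-3-[(tert-butyldimethylsilyl)oxy]-8-{(1S)-1-[(tert-butyldimethylsilyl)oxy]propyl}oxocane-5,6-diol | c1ccccc1COCC[C@H]1O[C@@H]([C@H](CC)O[Si](C)(C)C(C)(C)C)C[C@H](O)[C@H](O)C[C@H]1O[Si](C)(C)C(C)(C)C | intermediate
31 | 9,10-O-isopropylidene acetal of 30 (cis-fused dioxolane; 6R,7R,9R,10S,12R,13S) | c1ccccc1COCC[C@H]1O[C@@H]([C@H](CC)O[Si](C)(C)C(C)(C)C)C[C@@H]2OC(C)(C)O[C@@H]2C[C@H]1O[Si](C)(C)C(C)(C)C | intermediate
32 | C4 primary alcohol, 2-(oxocan-2-yl)ethanol carrying the 7,13-bis(tert-butyldimethylsilyl) ethers and the 9,10-acetonide | OCC[C@H]1O[C@@H]([C@H](CC)O[Si](C)(C)C(C)(C)C)C[C@@H]2OC(C)(C)O[C@@H]2C[C@H]1O[Si](C)(C)C(C)(C)C | intermediate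
33 | C4 aldehyde, 2-(oxocan-2-yl)acetaldehyde carrying the 7,13-bis(tert-butyldimethylsilyl) ethers and the 9,10-acetonide | O=CC[C@H]1O[C@@H]([C@H](CC)O[Si](C)(C)C(C)(C)C)C[C@@H]2OC(C)(C)O[C@@H]2C[C@H]1O[Si](C)(C)C(C)(C)C | intermediate
34 | 1,3-bis(triisopropylsilyl)propyne | CC(C)[Si](C(C)C)(C(C)C)CC#C[Si](C(C)C)(C(C)C)C(C)C | starting material
35 | 1-lithio-1,3-bis(triisopropylsilyl)propyne (lithiated at the propargylic carbon) | CC(C)[Si](C(C)C)(C(C)C)C([Li])C#C[Si](C(C)C)(C(C)C)C(C)C | intermediate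
36 | lithium alkoxide of the adduct of 35 to 33 (C3 silyl, C4 alkoxide, both new centres as mixtures) | CC(C)[Si](C(C)C)(C(C)C)C#CC([Si](C(C)C)(C(C)C)C(C)C)C(O[Li])C[C@H]1O[C@@H]([C@H](CC)O[Si](C)(C)C(C)(C)C)C[C@@H]2OC(C)(C)O[C@@H]2C[C@H]1O[Si](C)(C)C(C)(C)C | intermediate
37 | (3Z)-1-(triisopropylsilyl) enyne with the 7,13-bis(tert-butyldimethylsilyl) ethers and the 9,10-acetonide | CC(C)[Si](C(C)C)(C(C)C)C#C/C=C\C[C@H]1O[C@@H]([C@H](CC)O[Si](C)(C)C(C)(C)C)C[C@@H]2OC(C)(C)O[C@@H]2C[C@H]1O[Si](C)(C)C(C)(C)C | intermediate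
38 | (3Z,6R,7R,9R,10S,12R,13S)-6,12-epoxy-9,10-(isopropylidenedioxy)pentadec-3-en-1-yne-7,13-diol | C#C/C=C\C[C@H]1O[C@@H]([C@H](CC)O)C[C@@H]2OC(C)(C)O[C@@H]2C[C@H]1O | intermediate
39 | 7,13-di-O-acetate of 38 | C#C/C=C\C[C@H]1O[C@@H]([C@H](CC)OC(C)=O)C[C@@H]2OC(C)(C)O[C@@H]2C[C@H]1OC(C)=O | intermediate
40 | (3Z,6R,7R,9R,10S,12R,13S)-7,13-diacetoxy-6,12-epoxypentadec-3-en-1-yne-9,10-diol, i.e. (1S)-1-[(2R,4S,5R,7R,8R)-7-acetoxy-4,5-dihydroxy-8-[(2Z)-pent-2-en-4-yn-1-yl]oxocan-2-yl]propyl acetate | C#C/C=C\C[C@H]1O[C@@H]([C@H](CC)OC(C)=O)C[C@H](O)[C@H](O)C[C@H]1OC(C)=O | target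

Total step count: 25. Longest linear sequence: 24 steps (steps 1–9 and 11–25; step 10 is a one-step branch).

Steps most likely to fail

Step 18. Ionisation may take place at C6–O12 instead of C6–O10, because the six-membered oxocarbenium ion is intrinsically easier to form, which would lead to a tetrahydropyran. Hydride may also be delivered from the face away from the bridge, which would give the trans-oxocane. The fallback sets out from 28 and returns at 31; it closes the eight-membered ring through a thionium ion instead of opening a ketal. Thioketalisation with EtSH and Zn(OTf)2 in CH2Cl2 at 0 °C opens the bicycle to the open-chain diethyl dithioketal triol F1. Kinetic acetonide formation (2-methoxypropene, PPTS, 0 °C) ties up the cis-9,10-diol as the dioxolane with a free C12 hydroxyl F2, so that only O12 can cyclise. Silver-promoted hydroxy dithioketal cyclisation (AgClO4, NaHCO3, silica gel, 4 Å MS, MeNO2) should give the eight-membered S,O-ketal F3, the cis-dioxolane supplying the turn that medium-ring closure needs. Radical desulfurisation with Ph3SnH and 2,2′-azobis(isobutyronitrile) in toluene at 110 °C should then place hydrogen on C6 from the less hindered face and give 31.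

Step 16. The ketal is strained (C12 side chain endo, dioxane ring as a boat), so the acid equilibrium may stop at the monocyclic hemiketal or drain into an enol ether, and longer exposure to acid risks loss of a silyl ether. The fallback sets out from 24 and returns at 27; it forms the ketal irreversibly instead of by equilibration. The acetonide is removed first (PPTS, MeOH, rt) to give the dihydroxy dithiane F4. Thiophilic activation of the dithiane under buffered, anhydrous conditions (Hg(ClO4)2, CaCO3, THF/MeCN, 4 Å MS, 0 °C) then lets O10 and O12 trap the thionium intermediates in turn and should deliver 27 directly.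

Step 22. The strongly basic propargyl anion may cause β-elimination of the ring oxygen from the β-alkoxy aldehyde, or the Z selectivity may erode. The fallback sets out from 33 and returns at 38; it builds the enyne in two bond-forming steps under milder conditions. Stork–Zhao olefination (iodomethyltriphenylphosphonium iodide, NaN(SiMe3)2, THF/HMPA, −78 °C) should give the (Z)-vinyl iodide F5. Sonogashira coupling with ethynyltrimethylsilane (Pd(PPh3)4, CuI, i-Pr2NH, rt) should give the (Z)-trimethylsilyl enyne F6 with retention of geometry. n-Bu4NF in THF then removes all three silyl groups and gives 38.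

Further compounds
F1 | step 18 | open-chain diethyl dithioketal triol, (4R,6R,7S,9R,10S)-1-(benzyloxy)-4,10-bis[(tert-butyldimethylsilyl)oxy]-3,3-bis(ethylsulfanyl)dodecane-6,7,9-triol | CC[C@H](O[Si](C)(C)C(C)(C)C)[C@H](O)C[C@H](O)[C@H](O)C[C@@H](O[Si](C)(C)C(C)(C)C)C(SCC)(SCC)CCOCc1ccccc1
F2 | step 18 | 9,10-O-isopropylidene acetal of F1 with free C12 hydroxyl | CC[C@H](O[Si](C)(C)C(C)(C)C)[C@H](O)C[C@@H]1OC(C)(C)O[C@@H]1C[C@@H](O[Si](C)(C)C(C)(C)C)C(SCC)(SCC)CCOCc1ccccc1
F3 | step 18 | eight-membered S,O-ketal, 6-(ethylsulfanyl) derivative of 31 (C6 epimers) | c1ccccc1COCCC1(SCC)O[C@@H]([C@H](CC)O[Si](C)(C)C(C)(C)C)C[C@@H]2OC(C)(C)O[C@@H]2C[C@H]1O[Si](C)(C)C(C)(C)C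
F4 | step 16 | dihydroxy dithiane, 24 without the acetonide (free C10 and C12 hydroxyls) | CC[C@H](O[Si](C)(C)C(C)(C)C)[C@H](O)C[C@H](O)[C@H](OCc1ccc(OC)cc1)C[C@@H](O[Si](C)(C)C(C)(C)C)C1(CCOCc2ccccc2)SCCCS1
F5 | step 22 | (Z)-vinyl iodide (C3 iodide) with the 7,13-bis(tert-butyldimethylsilyl) ethers and the 9,10-acetonide | I/C=C\C[C@H]1O[C@@H]([C@H](CC)O[Si](C)(C)C(C)(C)C)C[C@@H]2OC(C)(C)O[C@@H]2C[C@H]1O[Si](C)(C)C(C)(C)C
F6 | step 22 | (3Z)-1-(trimethylsilyl) enyne with the 7,13-bis(tert-butyldimethylsilyl) ethers and the 9,10-acetonide | C[Si](C)(C)C#C/C=C\C[C@H]1O[C@@H]([C@H](CC)O[Si](C)(C)C(C)(C)C)C[C@@H]2OC(C)(C)O[C@@H]2C[C@H]1O[Si](C)(C)C(C)(C)C
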